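**Same track.** Left-handed product at 25.0 h reads 12.5 % in the north-east run and 10.1 % in the west run, in percent of both substrates charged. The two runs have the same partner charge, but c(left-handed substrate) is 0.25 M against 1 M. The new flask has that same partner charge, and its substrate lies between theirs.

| flask | left-handed substrate | right-handed substrate | partner | remark | time |
|---|---|---|---|---|---|
| north-east | 0.25 M | 0.25 M | 1.25 M (fed, over 12 h) | run made earlier |  |
| west | 1 M | 1 M | 1.25 M (fed, over 12 h) | run made earlier |  |
| east | 0.50 M | 0.50 M | 0.62 M (fed, over 12 h) | run made earlier |  |
| flask | 0.50 M | 0.50 M | 1.25 M (fed, over 12 h) |  | 40 h |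

| run | time / h | left-handed product / % | left-handed substrate / % |
|---|---|---|---|
| north-east | 3.00 | 0 | 46.5 |
| north-east | 6.00 | 2.7 | 47.8 |
| north-east | 10.0 | 4.6 | 46.5 |
| north-east | 15.0 | 8.6 | 41.3 |
| north-east | 20.0 | 9.0 | 40.1 |
| north-east | 25.0 | 12.5 | 40.7 |
| west | 2.00 | 1.6 | 49.8 |
| west | 3.00 | 0 | 48.6 |
| west | 4.00 | 0.9 | 48.4 |
| west | 6.00 | 1.1 | 49.1 |
| west | 10.0 | 3.4 | 46.8 |
| west | 15.0 | 7.1 | 43.2 |
| west | 25.0 | 10.1 | 39.1 |
| east | 2.00 | 0 | 49.9 |
| east | 4.00 | 1.6 | 49.1 |
| east | 6.00 | 0 | 46.6 |
| east | 12.0 | 2.3 | 47.4 |
| east | 25.0 | 6.2 | 44.9 |

(scatter of a reading: 1 percentage point)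

- amount of left-handed product in percent of the left-handed substrate and right-handed substrate together charged, at 8.0 h, 20 h and 40 h

- partner is single-handed; left-handed substrate and right-handed substrate are mirror images of each other, charged as a racemate, each of them at the stated concentration
- the handed part of partner does not stay in what it makes, so the products of the two hands are mirror images too

**Partner ledger.** I keep the books on the partner, charged in the flask at 1.25 M against 1.00 M of both substrates together. The first entry is left-handed product: by the readings at 25.0 h it holds 5.00 % of the partner charge in north-east and 16.2 % in west. Dividing each share by c(left-handed substrate) gives 0.200 /M and 0.162 /M. Their mean is 0.181 /M, my capture number: the share of partner caught as left-handed product by that time, per molar of left-handed substrate.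

**Other entries.** For the flask I reckon the first entry at 25.0 h as 9.04 %, so 91.0 % stands under right-handed product, other losses and partner still present. The west readings, with their scatter, suggest partner leaving: product gains 3.7 percentage points in 5.00 h, then less per hour, 3 points in 10.0 h, while left-handed substrate reads 43.2 % and then 39.1 %.

**My reckoning.** At this time and with this feed, percent product is the capture number times the whole partner charge, halved, so substrate cancels in my reckoning. The flask should read 11.3 % at 25.0 h.

**The forecast.** It gives 1.9 %, 8.3 % and 15.5 %, on the ground that “the rate is first order in substrate and in partner”. My figure, which is for 25.0 h, lies above its value at 20 h and below its value at 40 h.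

**The flask.** It gives 2.88 %, 9.81 % and 14.3 %, and the forecast holds.

    partner → decomposed reagent (k = 0.0150 /h)
    partner + right-handed substrate → right-handed product (k = 9.10 × 10⁻⁴ /M/h)
    2 partner → homo dimer (k = 0.0450 /M/h)
    left-handed substrate ⇌ achiral form (K = 0.0370, k = 0.0650 /h)
    partner + left-handed substrate → left-handed product (k = 0.0210 /M/h)
    right-handed substrate ⇌ achiral form (K = 0.0370, k = 0.0650 /h)

**Books closed.** At 40.0 h homo dimer holds 55.8 % of the flask's partner charge, more than the 11.4 % in left-handed product. My 11.3 % for 25.0 h lies between the flask's values at 20 h and 40 h. The east run did not enter the capture number, and the number gives that run 5.60 % at 25.0 h; the reading there is 6.2 %.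

(The numbers in the tables are calculated with constants of no real substance, noise included.)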